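**Strategy**

Everything rests on cutting ring A (C1–C6) into a four-carbon and a two-carbon piece. Ring A is a masked phloroglucinol: oxygens on C1, C3 and C5, the ring C (cyclobutyl)methyl group on C6. A Danheiser benzannulation exploits this alternation: a 3-alkoxycyclobutenone, whose alkoxy group is the enantiopure O3–C2′–C3′–C4′ chain of ring B, delivers C1–C4, and a triisopropylsiloxyalkyne from (−)-α-pinene delivers C5 and C6. One thermal operation forms C1–C6 and C4–C5, re-forms C1–C2 and aromatises ring A with every substituent placed. Ring B acylation, a carbene-catalysed annulation for the C4 arm and dearomative C6 prenylation complete the target.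

Key step: step 7

**Remarks on the chemistry**

- Numbering: ring A carbons are C1 (enol OH in the target), C2 (carries the ring B ketone carbon C4′), C3 (carries the ring B ether oxygen O3), C4 (carries the phenylpropanoic acid arm), C5 (ketone in the target) and C6 (quaternary). In ring B, C2′ is the O–CH(CH3) carbon and C3′ the CH(CH3) carbon next to C4′. Ring C is the cyclobutane.
- Assumption: the target is a vinylogous acid and is drawn as its C5-keto/C1-enol tautomer; the route delivers this tautomeric system.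
- Once the C5 silyl group is removed, C2 and C4 of the aryl ether are equivalent, so ring B closure cannot give regioisomers. The silyl group is therefore taken off before the acylation.
- Assumption: the facial sense of the catalysts in steps 10 and 11 cannot be predicted with certainty for this substrate; the antipode that gives the required configuration is to be fixed in first runs (both antipodes are available).
- Commercial (−)-α-pinene of high enantiomeric purity is assumed.

**Route**

Step 1
Reactants: 1 (−)-α-pinene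
Product: 3 cis-pinonic acid [2-[(1R,3R)-3-acetyl-2,2-dimethylcyclobutyl]acetic acid], via pinonaldehyde 2 (not isolated)
Conditions: RuCl3·xH2O (2 mol %), NaIO4 (4 equiv), MeCN/EtOAc/H2O, 0 °C → rt
Reagents that add atoms: sodium periodate, [Na+].[O-]I(=O)(=O)=O; water, O
Why: ruthenium tetroxide formed in situ cleaves the ring alkene oxidatively (ketone plus aldehyde, aldehyde on to acid) without touching the two ring stereocentres, so the cis-1,3 relationship and absolute configuration of 1 pass into 3.

Step 2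
Reactants: 3 cis-pinonic acid
Product: 4 methyl cis-pinonate
Conditions: MeI, K2CO3, DMF, rt
Reagents that add atoms: iodomethane, CI
Why: SN2 O-methylation of the carboxylate under weakly basic conditions that should not epimerise the centre next to the ketone.

Step 3
Reactants: 4 methyl cis-pinonate
Product: 5 methyl 2-[(1R,3S)-2,2-dimethyl-3-(prop-1-en-2-yl)cyclobutyl]acetate
Conditions: Ph3PCH3Br, KOtBu, THF, 0 °C → rt
Reagents that add atoms: methyltriphenylphosphonium bromide, C[P+](c1ccccc1)(c1ccccc1)c1ccccc1.[Br-]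
Why: Wittig methylenation; the non-stabilised ylide reacts with the methyl ketone and leaves the ester alone, and a slight deficit of base relative to the phosphonium salt limits enolisation at the ring carbon.

Step 4
Reactants: 5 isopropenyl ester
Product: 7 triisopropyl({3-[(1R,3S)-2,2-dimethyl-3-(prop-1-en-2-yl)cyclobutyl]prop-1-yn-1-yl}oxy)silane, via lithium ynolate 6 (not isolated)
Conditions: CH2Br2, lithium 2,2,6,6-tetramethylpiperidide (LiTMP), THF, −78 °C; LiN(SiMe3)2, then n-BuLi, −78 °C → rt; iPr3SiCl, −78 °C → rt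
Reagents that add atoms: dibromomethane, BrCBr; chlorotriisopropylsilane, CC(C)[Si](Cl)(C(C)C)C(C)C
Why: Kowalski ester homologation: LiCHBr2 adds to the ester, the derived α,α-dibromo ketone enolate undergoes Br/Li exchange and 1,2-shift to ynolate 6, and the bulky chlorosilane traps it on oxygen to give the isolable siloxyalkyne.

Step 5
Reactants: 8 methyl (R)-3-hydroxybutanoate
Product: 10 methyl (2R,3R)-3-hydroxy-2-methylbutanoate, via dilithium dianion 9 (not isolated)
Conditions: LiN(iPr)2 (2.2 equiv), THF, −78 → −20 °C; MeI, DMPU, −78 → 0 °C; 1 M HCl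
Reagents that add atoms: iodomethane, CI
Why: Fráter–Seebach alkylation: the chelated dianion 9 is methylated on the face opposite the C3 methyl group, which sets C2 as R and should give the anti (2R,3R) ester.

Step 6
Reactants: 10 methyl (2R,3R)-3-hydroxy-2-methylbutanoate (1.5 equiv); 11 3-ethoxycyclobut-2-en-1-one
Product: 12 methyl (2R,3R)-2-methyl-3-[(3-oxocyclobut-1-en-1-yl)oxy]butanoate
Conditions: pyridinium p-toluenesulfonate (5 mol %), toluene, 45 °C, reduced pressure (ethanol removed)
Reagents that add atoms: none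
Why: acid-catalysed alkoxy exchange of a vinylogous ester (the alcohol adds at C3 of the protonated enone, ethanol leaves), driven by removal of ethanol; only the O–H bond of 10 is broken, so C2′ and C3′ are retained.

Step 7
Reactants: 12 chiral 3-alkoxycyclobutenone (1.3 equiv); 7 siloxyalkyne
Product: 17 methyl (2R,3R)-3-[4-{[(1R,3S)-2,2-dimethyl-3-(prop-1-en-2-yl)cyclobutyl]methyl}-3-hydroxy-5-(triisopropylsilyloxy)phenoxy]-2-methylbutanoate, via vinylketene 13 (not isolated), via 4-vinylcyclobutenone 14 (not isolated), via dienylketene 15 (not isolated), via cyclohexadienone 16 (not isolated)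
Conditions: toluene (0.3 M), 80 °C, then 110 °C, Ar
Reagents that add atoms: none
Why: Thermal 4π ring opening of 12 gives vinylketene 13, whose ketene C=C adds [2+2] to the electron-rich ynol ether 7 to give 4-vinylcyclobutenone 14; a second 4π opening gives dienylketene 15, and 6π electrocyclisation followed by tautomerisation of dienone 16 gives phenol 17. The closest known reaction type is the thermal benzannulation of cyclobutenones with heteroatom-substituted alkynes, established for trialkylsiloxyalkynes and for 3-oxygenated cyclobutenones. Ring A is closed by the thermal disrotatory 6π electrocyclisation that re-forms C1–C2; the four-membered ring of 14 is transient. No stereocentre is created, and the four existing ones lie outside the reacting π systems and see only neutral heat. The step needs regioselectivity only, and the polarity of the partners secures it: the nucleophilic alkyne carbon carrying the cyclobutylmethyl group bonds to the ketene carbonyl carbon, so C1–C6 and C4–C5 form and the free hydroxyl sits on C1 beside C6. A later silyl shift between O1 and O5 would not matter, because both oxygens are freed in step 8.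

Step 8
Reactants: 17 phenol silyl ether
Product: 19 (2R,3R)-3-[4-{[(1R,3S)-2,2-dimethyl-3-(prop-1-en-2-yl)cyclobutyl]methyl}-3,5-dihydroxyphenoxy]-2-methylbutanoic acid, via desilylated methyl ester 18 (not isolated)
Conditions: Bu4NF, THF, 0 °C; then LiOH·H2O, THF/MeOH/H2O (degassed), rt; 1 M HCl to pH 3, 0 °C
Reagents that add atoms: lithium hydroxide, [Li+].[OH-]
Why: fluoride cleaves the aryl silyl ether and hydroxide saponifies the methyl ester; as phenoxide and carboxylate the β-aryloxy acid is protected against β-elimination and α-epimerisation, and with O1 and O5 both free C2 and C4 become equivalent.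

Step 9
Reactants: 19 dihydroxy acid
Product: 21 (2R,3R)-6-{[(1R,3S)-2,2-dimethyl-3-(prop-1-en-2-yl)cyclobutyl]methyl}-5,7-dihydroxy-2,3-dimethylchroman-4-one, via mixed anhydride 20 (not isolated)
Conditions: (CF3CO)2O (1.2 equiv), CH2Cl2 (0.02 M), −20 → 0 °C; then MeOH, aq. NaHCO3
Reagents that add atoms: none
Why: intramolecular Friedel–Crafts acylation through mixed anhydride 20; the phloroglucinol-type ring should attack without a Lewis acid at low temperature, where dilute CF3CO2H should not protonate the isopropenyl group, and either ortho position gives the same trans-2,3-dimethylchromanone with C2′ and C3′ unchanged.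

Step 10
Reactants: 21 chromanone; 22 3-phenylprop-2-ynal
Product: 23 (2R,3R,10S)-6-{[(1R,3S)-2,2-dimethyl-3-(prop-1-en-2-yl)cyclobutyl]methyl}-5-hydroxy-2,3-dimethyl-10-phenyl-2,3,9,10-tetrahydro-4H,8H-pyrano[2,3-f]chromene-4,8-dione
Conditions: aminoindanol-derived N-mesityl triazolium chloride precatalyst [2-mesityl-5a,10b-dihydro-4H,6H-indeno[2,1-b][1,2,4]triazolo[4,3-d][1,4]oxazin-2-ium chloride, one enantiomer] (10 mol %), toluene, 40 °C
Reagents that add atoms: none
Why: carbene-catalysed redox annulation of an ynal with an acidic phenol (Coates–Claisen type): C4, the only free ring carbon, bonds to the β-carbon of the α,β-unsaturated acyl azolium and O5 then closes the lactone; the new benzylic centre (S) is set by the aminoindanol backbone of the catalyst, which shields one face of the acyl azolium.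

Step 11
Reactants: 23 tricyclic lactone; 24 3-methylbut-2-en-1-yl acetate (prenyl acetate)
Product: 26 target acid, via dilithium phenoxide carboxylate 25 (not isolated)
Conditions: LiOH (2.05 equiv), THF/H2O, 0 °C; then Pd2(dba)3·CHCl3 (2.5 mol %), N,N′-[(1R,2R)-cyclohexane-1,2-diyl]bis[2-(diphenylphosphanyl)benzamide] or its antipode (7.5 mol %), 24 (1.2 equiv), 0 °C → rt; 1 M HCl to pH 3, 0 °C
Reagents that add atoms: lithium hydroxide, [Li+].[OH-]
Why: lactone hydrolysis gives phenoxide–carboxylate 25, and a Tsuji–Trost allylation with dearomatisation follows: the phenoxide attacks the π-prenyl complex of divalent palladium through C6 (flanked by two oxygens, less hindered than C4) at the unsubstituted allyl terminus, and the chiral bisphosphine pocket selects the face of ring A and so sets C6 as R, O-prenylation being reversible.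

**Compound list**

1 | (−)-α-pinene, (1S,5S)-2,6,6-trimethylbicyclo[3.1.1]hept-2-ene | CC1=CC[C@H]2C[C@@H]1C2(C)C | starting material
2 | cis-pinonaldehyde, 2-[(1R,3R)-3-acetyl-2,2-dimethylcyclobutyl]acetaldehyde (not isolated) | CC(=O)[C@@H]1C[C@H](CC=O)C1(C)C | intermediate
3 | cis-pinonic acid, 2-[(1R,3R)-3-acetyl-2,2-dimethylcyclobutyl]acetic acid | CC(=O)[C@@H]1C[C@H](CC(=O)O)C1(C)C | intermediate
4 | methyl cis-pinonate, methyl 2-[(1R,3R)-3-acetyl-2,2-dimethylcyclobutyl]acetate | CC(=O)[C@@H]1C[C@H](CC(=O)OC)C1(C)C | intermediate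
5 | methyl 2-[(1R,3S)-2,2-dimethyl-3-(prop-1-en-2-yl)cyclobutyl]acetate | C=C(C)[C@@H]1C[C@H](CC(=O)OC)C1(C)C | intermediate
6 | lithium 3-[(1R,3S)-2,2-dimethyl-3-(prop-1-en-2-yl)cyclobutyl]prop-1-yn-1-olate (ynolate, not isolated) | C=C(C)[C@@H]1C[C@H](CC#C[O-])C1(C)C.[Li+] | intermediate
7 | triisopropyl({3-[(1R,3S)-2,2-dimethyl-3-(prop-1-en-2-yl)cyclobutyl]prop-1-yn-1-yl}oxy)silane | C=C(C)[C@@H]1C[C@H](CC#CO[Si](C(C)C)(C(C)C)C(C)C)C1(C)C | intermediate
8 | methyl (R)-3-hydroxybutanoate | C[C@@H](O)CC(=O)OC | starting material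
9 | dilithium alkoxide enolate of 8 (not isolated) | C[C@@H]([O-])C=C([O-])OC.[Li+].[Li+] | intermediate
10 | methyl (2R,3R)-3-hydroxy-2-methylbutanoate (anti) | C[C@@H](O)[C@@H](C)C(=O)OC | intermediate
11 | 3-ethoxycyclobut-2-en-1-one | CCOC1=CC(=O)C1 | starting material
12 | methyl (2R,3R)-2-methyl-3-[(3-oxocyclobut-1-en-1-yl)oxy]butanoate | O=C1C=C(O[C@H](C)[C@@H](C)C(=O)OC)C1 | intermediate
13 | vinylketene, methyl (2R,3R)-2-methyl-3-[(4-oxobuta-1,3-dien-2-yl)oxy]butanoate (not isolated) | O=C=CC(=C)O[C@H](C)[C@@H](C)C(=O)OC | intermediate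
14 | 4-vinylcyclobutenone: 2-(cyclobutylmethyl)-3-(triisopropylsilyloxy)cyclobut-2-en-1-one carrying the 1-alkoxyvinyl group on C4 (not isolated, C4 configuration undefined) | C=C(C)[C@@H]1C[C@H](CC2=C(O[Si](C(C)C)(C(C)C)C(C)C)C(C(=C)O[C@H](C)[C@@H](C)C(=O)OC)C2=O)C1(C)C | intermediate
15 | dienylketene: 2-(cyclobutylmethyl)-3-(triisopropylsilyloxy)-5-alkoxyhexa-1,3,5-trien-1-one (not isolated) | C=C(C)[C@@H]1C[C@H](CC(=C=O)C(O[Si](C(C)C)(C(C)C)C(C)C)=CC(=C)O[C@H](C)[C@@H](C)C(=O)OC)C1(C)C | intermediate
16 | cyclohexa-2,4-dienone tautomer of 17 (not isolated) | C=C(C)[C@@H]1C[C@H](CC2=C(O[Si](C(C)C)(C(C)C)C(C)C)C=C(O[C@H](C)[C@@H](C)C(=O)OC)CC2=O)C1(C)C | intermediate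
17 | methyl (2R,3R)-3-[4-{[(1R,3S)-2,2-dimethyl-3-(prop-1-en-2-yl)cyclobutyl]methyl}-3-hydroxy-5-(triisopropylsilyloxy)phenoxy]-2-methylbutanoate | C=C(C)[C@@H]1C[C@H](Cc2c(O)cc(O[C@H](C)[C@@H](C)C(=O)OC)cc2O[Si](C(C)C)(C(C)C)C(C)C)C1(C)C | intermediate
18 | methyl (2R,3R)-3-[4-{[(1R,3S)-2,2-dimethyl-3-(prop-1-en-2-yl)cyclobutyl]methyl}-3,5-dihydroxyphenoxy]-2-methylbutanoate (not isolated) | C=C(C)[C@@H]1C[C@H](Cc2c(O)cc(O[C@H](C)[C@@H](C)C(=O)OC)cc2O)C1(C)C | intermediate
19 | (2R,3R)-3-[4-{[(1R,3S)-2,2-dimethyl-3-(prop-1-en-2-yl)cyclobutyl]methyl}-3,5-dihydroxyphenoxy]-2-methylbutanoic acid | C=C(C)[C@@H]1C[C@H](Cc2c(O)cc(O[C@H](C)[C@@H](C)C(=O)O)cc2O)C1(C)C | intermediate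
20 | mixed trifluoroacetic anhydride of 19 (not isolated) | C=C(C)[C@@H]1C[C@H](Cc2c(O)cc(O[C@H](C)[C@@H](C)C(=O)OC(=O)C(F)(F)F)cc2O)C1(C)C | intermediate
21 | (2R,3R)-6-{[(1R,3S)-2,2-dimethyl-3-(prop-1-en-2-yl)cyclobutyl]methyl}-5,7-dihydroxy-2,3-dimethylchroman-4-one | C=C(C)[C@@H]1C[C@H](Cc2c(O)cc3O[C@H](C)[C@@H](C)C(=O)c3c2O)C1(C)C | intermediate
22 | 3-phenylprop-2-ynal | O=CC#Cc1ccccc1 | starting material
23 | (2R,3R,10S)-6-{[(1R,3S)-2,2-dimethyl-3-(prop-1-en-2-yl)cyclobutyl]methyl}-5-hydroxy-2,3-dimethyl-10-phenyl-2,3,9,10-tetrahydro-4H,8H-pyrano[2,3-f]chromene-4,8-dione (δ-lactone across O5/C4 of ring A) | C=C(C)[C@@H]1C[C@H](Cc2c3OC(=O)C[C@@H](c4ccccc4)c3c5O[C@H](C)[C@@H](C)C(=O)c5c2O)C1(C)C | intermediate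
24 | 3-methylbut-2-en-1-yl acetate (prenyl acetate) | CC(=O)OCC=C(C)C | starting material
25 | dilithium (3S)-3-[(2R,3R)-6-{[(1R,3S)-2,2-dimethyl-3-(prop-1-en-2-yl)cyclobutyl]methyl}-5-hydroxy-2,3-dimethyl-7-oxido-4-oxochroman-8-yl]-3-phenylpropanoate (not isolated) | C=C(C)[C@@H]1C[C@H](Cc2c([O-])c([C@@H](CC(=O)[O-])c3ccccc3)c3O[C@H](C)[C@@H](C)C(=O)c3c2O)C1(C)C.[Li+].[Li+] | intermediate
26 | (3S)-3-[(2R,3R,6R)-6-{[(1R,3S)-2,2-dimethyl-3-(prop-1-en-2-yl)cyclobutyl]methyl}-5-hydroxy-2,3-dimethyl-6-(3-methylbut-2-en-1-yl)-4,7-dioxo-3,4,6,7-tetrahydro-2H-chromen-8-yl]-3-phenylpropanoic acid | C=C(C)[C@@H]1C[C@H](C[C@@]2(CC=C(C)C)C(=O)C([C@@H](CC(=O)O)c3ccccc3)=C3O[C@H](C)[C@@H](C)C(=O)C3=C2O)C1(C)C | target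

**Step count**

Total: 11 steps. Longest linear sequence: 9 steps (1 → 3 → 4 → 5 → 7 → 17 → 19 → 21 → 23 → 26).

**Steps most likely to fail, with fallbacks**

Step 7. What may go wrong: polymerisation of the donor-substituted cyclobutenone or loss of its β-alkoxy ester chain before the vinylketene is trapped, and consumption of the product phenol by ketene acylation. Fallback (sets out from 11 and 7, comes back at 17): the chiral chain is attached after the annulation. Dilute aqueous HCl hydrolyses 11 to cyclobutane-1,3-dione F1. Silylation with tBuMe2SiCl/Et3N gives 3-(tert-butyldimethylsilyloxy)cyclobut-2-en-1-one F2. Heating F2 with 7 in toluene, the documented pairing of a silyloxycyclobutenone with a silyloxyalkyne, should give the doubly silylated phloroglucinol 5-(tert-butyldimethylsilyloxy)-2-(cyclobutylmethyl)-3-(triisopropylsilyloxy)phenol F3. K2CO3/MeOH should remove only the unhindered aryl tert-butyldimethylsilyl group and give the benzene-1,3-diol mono(triisopropylsilyl) ether F4. Mitsunobu etherification (PPh3, DIAD, toluene) of the unflanked hydroxyl of F4 with methyl (2R,3S)-3-hydroxy-2-methylbutanoate F5 goes with inversion at the carbinol carbon and gives 17. F5 comes from the syn-selective boron aldol reaction (Bu2BOTf, iPr2NEt) of commercial (R)-4-benzyl-3-propanoyloxazolidin-2-one with acetaldehyde, which gives (R)-4-benzyl-3-[(2R,3S)-3-hydroxy-2-methylbutanoyl]oxazolidin-2-one F6, followed by NaOMe/MeOH. This detour also makes step 6 unnecessary.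

Step 11. What may go wrong: poor facial selectivity at C6, because the existing stereocentres are remote and the ligand must do all the work, and competing attack through C4 or oxygen. Fallback (sets out from 23, comes back at 26): no induction is attempted. Aqueous KOH opens the lactone and prenyl bromide alkylates the phloroglucinol dianion at C6 at 0 °C, the classical way to gem-dialkylated acylphloroglucinols. This should give 26 together with its C6 epimer, the (6S) diastereomer of 26 F7; the two are diastereomers and are separated by preparative HPLC.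

Step 10. What may go wrong: O-acylation without C–C bond formation at the acyl-deactivated ring, or poor facial selectivity at the benzylic carbon. Fallback (sets out from 21, comes back at 23): magnesium-mediated ortho-formylation (MgCl2, Et3N, paraformaldehyde, MeCN, reflux) puts an aldehyde on C4 and gives the 8-formylchromanone F8. (Triphenylphosphoranylidene)ketene, Ph3P=C=C=O, in toluene acylates O5 and closes the ring by intramolecular Wittig reaction to the pyrano[2,3-f]chromene-4,8-dione (coumarin) F9. Hayashi–Miyaura addition of PhB(OH)2 [Rh(acac)(C2H4)2, (S)-Segphos, dioxane/H2O, 60 °C] then sets the benzylic centre under ligand control and gives 23.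

**Further compounds**

F1 | step 7 | cyclobutane-1,3-dione | O=C1CC(=O)C1
F2 | step 7 | 3-(tert-butyldimethylsilyloxy)cyclobut-2-en-1-one | CC(C)(C)[Si](C)(C)OC1=CC(=O)C1
F3 | step 7 | 5-(tert-butyldimethylsilyloxy)-2-{[(1R,3S)-2,2-dimethyl-3-(prop-1-en-2-yl)cyclobutyl]methyl}-3-(triisopropylsilyloxy)phenol | C=C(C)[C@@H]1C[C@H](Cc2c(O)cc(O[Si](C)(C)C(C)(C)C)cc2O[Si](C(C)C)(C(C)C)C(C)C)C1(C)C
F4 | step 7 | 4-{[(1R,3S)-2,2-dimethyl-3-(prop-1-en-2-yl)cyclobutyl]methyl}-5-(triisopropylsilyloxy)benzene-1,3-diol | C=C(C)[C@@H]1C[C@H](Cc2c(O)cc(O)cc2O[Si](C(C)C)(C(C)C)C(C)C)C1(C)C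
F5 | step 7 | methyl (2R,3S)-3-hydroxy-2-methylbutanoate | C[C@H](O)[C@@H](C)C(=O)OC
F6 | step 7 | (R)-4-benzyl-3-[(2R,3S)-3-hydroxy-2-methylbutanoyl]oxazolidin-2-one | C[C@H](O)[C@@H](C)C(=O)N1[C@H](Cc2ccccc2)COC1=O
F7 | step 11 | (6S) diastereomer of 26 (C6 epimer) | C=C(C)[C@@H]1C[C@H](C[C@]2(CC=C(C)C)C(=O)C([C@@H](CC(=O)O)c3ccccc3)=C3O[C@H](C)[C@@H](C)C(=O)C3=C2O)C1(C)C
F8 | step 10 | (2R,3R)-6-{[(1R,3S)-2,2-dimethyl-3-(prop-1-en-2-yl)cyclobutyl]methyl}-5,7-dihydroxy-2,3-dimethyl-4-oxochroman-8-carbaldehyde | C=C(C)[C@@H]1C[C@H](Cc2c(O)c(C=O)c3O[C@H](C)[C@@H](C)C(=O)c3c2O)C1(C)C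
F9 | step 10 | (2R,3R)-6-{[(1R,3S)-2,2-dimethyl-3-(prop-1-en-2-yl)cyclobutyl]methyl}-5-hydroxy-2,3-dimethyl-2,3-dihydro-4H,8H-pyrano[2,3-f]chromene-4,8-dione | C=C(C)[C@@H]1C[C@H](Cc2c3OC(=O)C=Cc3c5O[C@H](C)[C@@H](C)C(=O)c5c2O)C1(C)C
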